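**Retrosynthetic overview**

- Ring B (C5–C10, drimane numbering) carries oxygen at the para-related C6 and C9 and one carbon each at C10 (methyl) and C8 (C12). This is the pattern of 2,6-dimethyl-1,4-benzoquinone. Ring A (C1–C5, C10) is a plain carbocycle ending in the C4 gem-dimethyl carbon, and the C5/C10 fusion of the target is cis.
- Late disconnections: the C6–O ester bond (Mitsunobu, inversion), the C12 aldehyde (allylic oxidation of the C8 methyl), the C11 acid (C9 ketone → methylene → diol → acid), and the saturation of ring A.
- Key disconnection: C1–C10 and C4–C5, by a catalytic enantioselective [4+2] cycloaddition of the quinone with 4-methylpenta-1,3-diene.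
- Ring order: ring B is bought as the quinone, ring A is closed in step 1, and no ring is formed afterwards.

Key step: step 1

Convention: drimane numbering; β is the face of ring B that carries the C10 methyl group. The target then has H-5, the C6 acyloxy group and the C9 hydroxyl on the β face and C11 on the α face.

Assumption: the target is made as the open hydroxy acid–enal that is drawn; a possible ring–chain equilibrium between the C11 acid and the C12 aldehyde is not treated as a separate compound.

Assumption: the (R)-configured oxazaborolidinium cation is assigned to the required alkene face from the usual pre-transition-state model of these cations; if the sense is the opposite, the equally accessible (S) antipode replaces it with no other change.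

**Route**

Step 1
Reactants: 1 2,6-dimethyl-1,4-benzoquinone; 2 4-methylpenta-1,3-diene
Product: 3 (4aR,8aS)-2,5,5,8a-tetramethyl-4a,5,8,8a-tetrahydronaphthalene-1,4-dione (cis-fused enedione)
Conditions: (R)-3,3-diphenyl-1-(o-tolyl)tetrahydropyrrolo[1,2-c][1,3,2]oxazaborole (20 mol %), Tf2NH (18 mol %), 2 (5 equiv, freshly distilled), CH2Cl2, −78 → −20 °C
Reagents that add atoms: none
Why: The protonated oxazaborolidine binds the less hindered C6 carbonyl (the one between the two CH positions of 1) and lowers the LUMO of the C5=C10 alkene, so that the diene adds in a concerted, asynchronous [4+2] cycloaddition in which its unsubstituted CH2 terminus (C1, largest HOMO coefficient) leads the bonding to the β-carbon C10 and its gem-dimethyl terminus (C4) closes onto the α-carbon C5. The closest known reaction type is the oxazaborolidinium-catalysed enantioselective Diels–Alder reaction of 2,6-disubstituted 1,4-benzoquinones with terminally substituted dienes. Ring A is closed as a six-membered carbocycle by intermolecular [4+2] annulation onto ring B. The cis relation of H-5 and the C10 methyl follows from suprafacial addition to the ring alkene, and the absolute configuration of both centres comes from the catalyst, whose aryl group covers one face of the bound alkene. The step needs regioselectivity (gem-dimethyl carbon at C5, not at the methyl-bearing C10) and face selectivity: the first is secured by coordination at the C6 carbonyl together with the avoidance of two adjacent quaternary carbons, the second by the chiral cation. Site selectivity does not arise because the two quinone alkenes are equivalent by symmetry, endo/exo selectivity is irrelevant because neither diene terminus becomes a stereocentre, and the hindered trisubstituted alkene left in 3 should not react again.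

Step 2
Reactants: 3 cis-fused enedione
Product: 4 6α-hydroxy enone (C6 alcohol with OH trans to H-5, C9 ketone retained)
Conditions: NaBH4, CeCl3·7H2O, MeOH, −78 °C
Reagents that add atoms: none
Why: Luche 1,2-reduction should take place at the less hindered C6 carbonyl (C9 is flanked by the quaternary C10 and the methyl-bearing C8), with hydride entering from the convex β face, syn to H-5 and anti to ring A, to give the 6α-alcohol, whose configuration is inverted on purpose in step 11, and after which C5 can no longer epimerise.

Step 3
Reactants: 4 6α-hydroxy enone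
Product: 5 6α-tert-butyldimethylsilyl ether of 4
Conditions: TBSOTf, 2,6-lutidine, CH2Cl2, −78 → 0 °C
Reagents that add atoms: tert-butyldimethylsilyl trifluoromethanesulfonate, CC(C)(C)[Si](C)(C)OS(=O)(=O)C(F)(F)F
Why: Silylation of a hindered secondary alcohol with the silyl triflate is a standard protection, and the bulky ether on the α face should later help to keep osmium away from the C7=C8 alkene.

Step 4
Reactants: 5 silyl ether with C2=C3 and C7=C8 alkenes
Product: 6 6α-silyloxy enone with saturated ring A
Conditions: 2-nitrobenzenesulfonylhydrazide, Et3N, CH2Cl2, rt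
Reagents that add atoms: none
Why: Diimide reduction transfers two hydrogen atoms in a concerted syn fashion to the unconjugated cis-disubstituted C2=C3 alkene far faster than to the trisubstituted, conjugated C7=C8 alkene, and it leaves the ketone and the allylic C–O bond untouched while creating no stereocentre.

Step 5
Reactants: 6 6α-silyloxy C9 ketone
Product: 7 6α-silyloxy-7,9(11)-diene (exocyclic methylene at C9)
Conditions: (C5H5)2Ti(CH3)2 (3 equiv), toluene/THF, 70 °C, dark
Reagents that add atoms: dimethyltitanocene, C[Ti](C)(C1C=CC=C1)C1C=CC=C1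
Why: Petasis methylenation, in which the non-basic titanium methylidene formed on heating adds to the carbonyl by [2+2] cycloaddition and cycloreversion, is suited to this hindered enone carbonyl next to a quaternary carbon, where phosphorus ylides are too bulky and too basic.

Step 6
Reactants: 7 7,9(11)-diene
Product: 8 6α-silyloxy-9β,11-diol (tertiary OH β, CH2OH α)
Conditions: OsO4 (2 mol %), NMO (1.1 equiv), acetone/H2O, 0 °C
Reagents that add atoms: osmium tetroxide, O=[Os](=O)(=O)=O; N-methylmorpholine N-oxide, C[N+]1([O-])CCOCC1; water, O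
Why: Upjohn dihydroxylation should add OsO4 suprafacially ([3+2]) to the terminal, most accessible 1,1-disubstituted alkene rather than to the trisubstituted ring alkene flanked by the silyloxy-bearing C6, and from the convex β face because ring A and the silyloxy group cover the α face, which places the C9 hydroxyl β and C11 α as in the target.

Step 7
Reactants: 8 9β,11-diol
Product: 10 6α-silyloxy-9β-hydroxy-11-oic acid, via hydroxy aldehyde 9 (not isolated)
Conditions: TEMPO (10 mol %), NaClO2 (2 equiv), NaOCl (2 mol %), MeCN/phosphate buffer pH 6.7, 35 °C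
Reagents that add atoms: sodium chlorite, [Na+].[O-]Cl=O
Why: The TEMPO/chlorite oxidation (oxoammonium oxidation to the aldehyde, then chlorite oxidation to the acid) converts only the primary alcohol, since the tertiary alcohol is inert, the near-neutral buffer spares the silyl ether, and C9 bears no hydrogen and cannot epimerise.

Step 8
Reactants: 10 hydroxy acid
Product: 11 allyl ester of 10
Conditions: allyl bromide, Cs2CO3, DMF, 0 °C → rt
Reagents that add atoms: allyl bromide, C=CCBr
Why: SN2 O-alkylation of the caesium carboxylate masks the acid as an ester that is removable under neutral palladium catalysis at the end, while the tertiary alcohol is not alkylated by carbonate.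

Step 9
Reactants: 11 allyl ester with C8 methyl group
Product: 13 allyl 6α-silyloxy-9β-hydroxy-12-oxo-7-en-11-oate (C12 enal), via allylic alcohol 12 (not isolated)
Conditions: SeO2 (2.5 equiv), 1,4-dioxane, 80 °C
Reagents that add atoms: selenium dioxide, O=[Se]=O
Why: Selenium dioxide allylic oxidation (ene reaction, [2,3]-sigmatropic shift, then further oxidation of the allylic alcohol) should occur at the methyl group on the more substituted alkene carbon C8, the only hydrogen-bearing substituent at that end because C9 is fully substituted, and gives the conjugated aldehyde.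

Step 10
Reactants: 13 silyl-protected enal
Product: 14 allyl 6α,9β-dihydroxy-12-oxo-7-en-11-oate
Conditions: HF·pyridine, pyridine, THF, 0 °C → rt
Reagents that add atoms: none
Why: Fluoride-mediated desilylation under buffered conditions frees the C6 alcohol without affecting the enal, the allyl ester or the tertiary alcohol.

Step 11
Reactants: 14 6α-alcohol; 15 (2E,4E,6E)-octa-2,4,6-trienoic acid
Product: 16 allyl 9β-hydroxy-6β-[(2E,4E,6E)-octa-2,4,6-trienoyloxy]-12-oxo-7-en-11-oate
Conditions: PPh3, DIAD, 15 (2 equiv), toluene, 0 °C → rt, dark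
Reagents that add atoms: none
Why: In this Mitsunobu esterification the alkoxyphosphonium ion of the secondary C6 alcohol should be displaced by the trienoate in an SN2 process from the open β face, inverting C6 to the required 6β-acyloxy configuration, while the electron-poor enal disfavours ionisation and SN2′ attack at the fully substituted C8 and the tertiary C9 alcohol does not react.

Step 12
Reactants: 16 allyl ester
Product: 17 target, 9β-hydroxy-6β-[(2E,4E,6E)-octa-2,4,6-trienoyloxy]-12-oxo-5β-drim-7-en-11-oic acid
Conditions: Pd(PPh3)4 (5 mol %), PhNHMe (3 equiv), THF, rt, dark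
Reagents that add atoms: none
Why: Tsuji–Trost deallylation, in which zerovalent palladium ionises only the unhindered allyl ester to a π-allyl complex that N-methylaniline captures, frees the acid under neutral conditions that spare the trienoate, the enal and the hindered allylic C6 ester.

**Compound list**

1 | 2,6-dimethyl-1,4-benzoquinone | CC1=CC(=O)C=C(C)C1=O | starting material
2 | 4-methylpenta-1,3-diene | CC(C)=CC=C | starting material
3 | (4aR,8aS)-2,5,5,8a-tetramethyl-4a,5,8,8a-tetrahydronaphthalene-1,4-dione; cis-fused, C6 and C9 ketones, C7=C8 and C2=C3 alkenes, H-5 and C10 methyl both β | O=C1C=C(C)C(=O)[C@@]2(C)CC=CC(C)(C)[C@@H]12 | intermediate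
4 | 6α-hydroxy derivative of 3 (C6 alcohol, OH trans to H-5; C9 ketone) | O[C@H]1C=C(C)C(=O)[C@@]2(C)CC=CC(C)(C)[C@@H]12 | intermediate
5 | 6α-tert-butyldimethylsilyl ether of 4 | CC(C)(C)[Si](C)(C)O[C@H]1C=C(C)C(=O)[C@@]2(C)CC=CC(C)(C)[C@@H]12 | intermediate
6 | 6α-silyloxy-11-nor-5β-drim-7-en-9-one (ring A saturated) | CC(C)(C)[Si](C)(C)O[C@H]1C=C(C)C(=O)[C@@]2(C)CCCC(C)(C)[C@@H]12 | intermediate
7 | 6α-silyloxy-5β-drima-7,9(11)-diene | CC(C)(C)[Si](C)(C)O[C@H]1C=C(C)C(=C)[C@@]2(C)CCCC(C)(C)[C@@H]12 | intermediate
8 | 6α-silyloxy-5β-drim-7-ene-9β,11-diol | CC(C)(C)[Si](C)(C)O[C@H]1C=C(C)[C@@](O)(CO)[C@@]2(C)CCCC(C)(C)[C@@H]12 | intermediate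
9 | 6α-silyloxy-9β-hydroxy-5β-drim-7-en-11-al | CC(C)(C)[Si](C)(C)O[C@H]1C=C(C)[C@@](O)(C=O)[C@@]2(C)CCCC(C)(C)[C@@H]12 | intermediate (not isolated)
10 | 6α-silyloxy-9β-hydroxy-5β-drim-7-en-11-oic acid | CC(C)(C)[Si](C)(C)O[C@H]1C=C(C)[C@@](O)(C(=O)O)[C@@]2(C)CCCC(C)(C)[C@@H]12 | intermediate
11 | allyl 6α-silyloxy-9β-hydroxy-5β-drim-7-en-11-oate | CC(C)(C)[Si](C)(C)O[C@H]1C=C(C)[C@@](O)(C(=O)OCC=C)[C@@]2(C)CCCC(C)(C)[C@@H]12 | intermediate
12 | allyl 6α-silyloxy-9β,12-dihydroxy-5β-drim-7-en-11-oate | CC(C)(C)[Si](C)(C)O[C@H]1C=C(CO)[C@@](O)(C(=O)OCC=C)[C@@]2(C)CCCC(C)(C)[C@@H]12 | intermediate (not isolated)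
13 | allyl 6α-silyloxy-9β-hydroxy-12-oxo-5β-drim-7-en-11-oate | CC(C)(C)[Si](C)(C)O[C@H]1C=C(C=O)[C@@](O)(C(=O)OCC=C)[C@@]2(C)CCCC(C)(C)[C@@H]12 | intermediate
14 | allyl 6α,9β-dihydroxy-12-oxo-5β-drim-7-en-11-oate | O[C@H]1C=C(C=O)[C@@](O)(C(=O)OCC=C)[C@@]2(C)CCCC(C)(C)[C@@H]12 | intermediate
15 | (2E,4E,6E)-octa-2,4,6-trienoic acid | C/C=C/C=C/C=C/C(=O)O | starting material
16 | allyl 9β-hydroxy-6β-[(2E,4E,6E)-octa-2,4,6-trienoyloxy]-12-oxo-5β-drim-7-en-11-oate | C/C=C/C=C/C=C/C(=O)O[C@@H]1C=C(C=O)[C@@](O)(C(=O)OCC=C)[C@@]2(C)CCCC(C)(C)[C@@H]12 | intermediate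
17 | 9β-hydroxy-6β-[(2E,4E,6E)-octa-2,4,6-trienoyloxy]-12-oxo-5β-drim-7-en-11-oic acid | C/C=C/C=C/C=C/C(=O)O[C@@H]1C=C(C=O)[C@@](O)(C(=O)O)[C@@]2(C)CCCC(C)(C)[C@@H]12 | target

**Step count**

Total: 12 steps. Longest linear sequence: 12 steps (1 and 2 → 17); acid 15 enters in step 11.

**Steps most likely to fail**

Step 1. The cycloaddition may stall because the cis-methyl group at the diene terminus disfavours the s-cis conformer, the diene may be consumed by acid-induced oligomerisation, or the catalyst may discriminate the two alkene faces poorly. The fallback sets out from 1 and 2 and gives up catalytic enantiocontrol. The cycloaddition is driven with the stronger achiral Lewis acid SnCl4 (CH2Cl2, −78 → −20 °C), which binds the same C6 carbonyl and should give 3 together with the (4aS,8aR) enantiomer of the adduct F1. Luche reduction of the mixture gives 4 and the enantiomeric alcohol F2. Esterification with (S)-2-methoxy-2-phenylacetic acid (EDC, DMAP, CH2Cl2) gives the (S)-O-methylmandelate of 4 F3 and the (S)-O-methylmandelate of the enantiomeric alcohol F4, which are separated by chromatography or crystallisation. Methanolysis of F3 (K2CO3, MeOH) returns to the route at 4.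

Step 6. Osmylation may occur at the ring alkene C7=C8 instead of, or in addition to, the exocyclic alkene, since the two belong to one conjugated diene. The fallback sets out from 7 and builds the C9 carbinol by enolate oxidation instead. Hydroboration with 9-BBN (THF, rt) is expected at the terminal carbon of the exocyclic alkene only, with hydrogen delivered to C9 from the β face, and gives the C11 organoborane F5. This is oxidised in the same flask (NaOH, H2O2) to the primary C11 alcohol F6. TEMPO/NaClO2 oxidation gives the C11 carboxylic acid F7, and allylation (allyl bromide, Cs2CO3, DMF) gives the allyl ester F8. Deprotonation at C9 with KN(SiMe3)2 (THF, −78 °C) and oxidation of the enolate at its α-carbon from the β face with 2-(phenylsulfonyl)-3-phenyloxaziridine should install the 9β-hydroxyl and rejoin the route at 11.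

Step 11. The activated C6 oxygen may be lost by anti elimination with H-5 to a conjugated dienal, or the ester may form with retention through acyl transfer if SN2 attack is slowed by the flanking quaternary carbons. The fallback sets out from 14 and separates inversion from acylation. Tf2O and pyridine (CH2Cl2, −30 °C) give the 6α-triflate F9. The small, weakly basic nitrite ion (Bu4NNO2, toluene, rt) displaces it to the 6β-nitrite ester F10, which hydrolyses on aqueous work-up to the 6β-alcohol F11 (Lattrell–Dax inversion). Acylation with retention by the mixed 2,4,6-trichlorobenzoic anhydride of 15 F12 (from 15, 2,4,6-trichlorobenzoyl chloride and Et3N; then DMAP, toluene; Yamaguchi esterification) returns to the route at 16.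

**Further compounds**

F1 | step 1 | (4aS,8aR)-2,5,5,8a-tetramethyl-4a,5,8,8a-tetrahydronaphthalene-1,4-dione (enantiomer of 3) | O=C1C=C(C)C(=O)[C@]2(C)CC=CC(C)(C)[C@H]12
F2 | step 1 | enantiomer of alcohol 4 | O[C@@H]1C=C(C)C(=O)[C@]2(C)CC=CC(C)(C)[C@H]12
F3 | step 1 | (S)-2-methoxy-2-phenylacetate of 4 | CO[C@H](C(=O)O[C@H]1C=C(C)C(=O)[C@@]2(C)CC=CC(C)(C)[C@@H]12)c1ccccc1
F4 | step 1 | (S)-2-methoxy-2-phenylacetate of the enantiomer of 4 | CO[C@H](C(=O)O[C@@H]1C=C(C)C(=O)[C@]2(C)CC=CC(C)(C)[C@H]12)c1ccccc1
F5 | step 6 | 11-(9-borabicyclo[3.3.1]nonan-9-yl)-6α-silyloxy-5β,9β-H-drim-7-ene | CC(C)(C)[Si](C)(C)O[C@H]1C=C(C)[C@@H](CB3C4CCCC3CCC4)[C@@]2(C)CCCC(C)(C)[C@@H]12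
F6 | step 6 | 6α-silyloxy-5β,9β-H-drim-7-en-11-ol | CC(C)(C)[Si](C)(C)O[C@H]1C=C(C)[C@@H](CO)[C@@]2(C)CCCC(C)(C)[C@@H]12
F7 | step 6 | 6α-silyloxy-5β,9β-H-drim-7-en-11-oic acid | CC(C)(C)[Si](C)(C)O[C@H]1C=C(C)[C@@H](C(=O)O)[C@@]2(C)CCCC(C)(C)[C@@H]12
F8 | step 6 | allyl 6α-silyloxy-5β,9β-H-drim-7-en-11-oate | CC(C)(C)[Si](C)(C)O[C@H]1C=C(C)[C@@H](C(=O)OCC=C)[C@@]2(C)CCCC(C)(C)[C@@H]12
F9 | step 11 | allyl 9β-hydroxy-12-oxo-6α-(trifluoromethanesulfonyloxy)-5β-drim-7-en-11-oate | FC(F)(F)S(=O)(=O)O[C@H]1C=C(C=O)[C@@](O)(C(=O)OCC=C)[C@@]2(C)CCCC(C)(C)[C@@H]12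
F10 | step 11 | allyl 9β-hydroxy-6β-nitrosooxy-12-oxo-5β-drim-7-en-11-oate | O=NO[C@@H]1C=C(C=O)[C@@](O)(C(=O)OCC=C)[C@@]2(C)CCCC(C)(C)[C@@H]12
F11 | step 11 | allyl 6β,9β-dihydroxy-12-oxo-5β-drim-7-en-11-oate | O[C@@H]1C=C(C=O)[C@@](O)(C(=O)OCC=C)[C@@]2(C)CCCC(C)(C)[C@@H]12
F12 | step 11 | (2E,4E,6E)-octa-2,4,6-trienoic 2,4,6-trichlorobenzoic anhydride | C/C=C/C=C/C=C/C(=O)OC(=O)c1c(Cl)cc(Cl)cc1Cl
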